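## Retrosynthetic overview

1. The last bond made is the angelate ester at O3. It is put on a free 3β-alcohol that already carries the 4β-acetate.
2. The 3β-OH/4β-OAc pair comes in one step from the C3=C4 olefin of (5R,10R)-eudesma-3,7(11)-dien-8-one. A Woodward–Prévost cis-oxygenation works on the hindered β face and leaves the acetate on the tertiary, axial oxygen.
3. Both rings of that dienone come from one acyclic C15 enyne silyl dienol ether in a single enantioselective gold-catalysed cascade. C4–C5 closes ring A first, then C9–C10 closes ring B in the same event.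
4. The acyclic chain is cut at C6–C7 into an (E)-allylic bromide, pent-3-yn-2-one and a methyl cuprate (three-component coupling).
5. The bromide, with its E-alkene already in place, comes from geranyl acetate. The isopropylidene end is cut off and rebuilt as a methyl-capped alkyne.

**Structure read from the SMILES:** a trans-decalin eudesmane, (3S,4R,5R,10R). It has 3β-angeloyloxy (equatorial), 4β-acetoxy (axial), 4α-Me, 5α-H, 10β-Me, a C8 ketone and a C7=C11 isopropylidene. The ester is Z.

**Numbering:** eudesmane numbering is used for the acyclic precursors too. Ring A is C1–C5 plus C10. Ring B is C5–C10. C14 is the methyl on C10, C15 the methyl on C4, and C11–C13 the isopropylidene.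

**Ligand:** step 7 is written for the antipode that gives the (5R,10R) series. Both ligand antipodes are sold, and the first run settles the choice.

## Route

Step 1
Reactants: 1 geranyl acetate
Product: 3 (E)-3-methyl-6-oxohex-2-en-1-yl acetate, via secondary ozonide 2 (not isolated)
Conditions: O3 (1.0 equiv), CH2Cl2, −78 °C; Me2S, −78 °C to rt
Reagents that add atoms: ozone, [O-][O+]=O
Why: Chemoselective ozonolysis, in which the distal trisubstituted C=C is clearly more electron-rich than the one deactivated by the allylic acetate, so one equivalent of O3 cleaves only the distal bond and leaves the E-alkene (later C5=C10) untouched; no stereocentre is formed.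

Step 2
Reactants: 3 (E)-3-methyl-6-oxohex-2-en-1-yl acetate
Product: 5 (E)-3-methylhept-2-en-6-yn-1-ol, via enynyl acetate 4 (not isolated)
Conditions: MeC(O)C(N2)P(O)(OMe)2 (1.2 equiv), K2CO3 (2.5 equiv), MeOH, 0 °C to rt
Reagents that add atoms: dimethyl (1-diazo-2-oxopropyl)phosphonate, CC(=O)C(=[N+]=[N-])P(=O)(OC)OC
Why: Ohira–Bestmann (Seyferth–Gilbert) homologation turns the enolisable aldehyde into the terminal alkyne (new carbon = C4), and the same K2CO3/MeOH medium transesterifies the allylic acetate, so alkyne formation and deprotection cost one step; no stereocentre is formed.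

Step 3
Reactants: 5 (E)-3-methylhept-2-en-6-yn-1-ol
Product: 7 (E)-3-methyloct-2-en-6-yn-1-ol, via dilithio dianion 6 (not isolated)
Conditions: n-BuLi (2.1 equiv), THF, −78 to 0 °C; MeI (1.05 equiv), DMPU, 0 °C to rt; H2O
Reagents that add atoms: iodomethane, CI
Why: Acetylide alkylation, in which the carbanion of the O,C-dianion is far more nucleophilic toward MeI than the lithium alkoxide, so one equivalent of MeI gives only C-methylation (C15) and the alkene geometry is not touched.

Step 4
Reactants: 7 (E)-3-methyloct-2-en-6-yn-1-ol
Product: 8 (E)-1-bromo-3-methyloct-2-en-6-yne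
Conditions: CBr4, PPh3, CH2Cl2, 0 °C
Reagents that add atoms: tetrabromomethane, BrC(Br)(Br)Br
Why: Appel reaction, a neutral SN2 displacement of the activated primary hydroxyl that gives the allylic bromide without allylic transposition or E/Z scrambling and leaves the alkyne alone.

Step 5
Reactants: 8 (E)-1-bromo-3-methyloct-2-en-6-yne; 9 pent-3-yn-2-one
Product: 11 (E)-6-methyl-3-(propan-2-ylidene)undec-5-en-9-yn-2-one, via lithium allenolate 10 (not isolated)
Conditions: MeLi (2.4 equiv), CuI (1.2 equiv), Et2O, 0 °C; 9 (1.2 equiv), THF, −78 °C; 8 (1.0 equiv), DMPU, −78 to 0 °C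
Reagents that add atoms: methyllithium MeLi, [Li]C
Why: Tandem cuprate conjugate addition/enolate alkylation, in which Me2CuLi adds 1,4 to the ynone and allenolate 10 is allylated at its central carbon (C7) by the primary allylic bromide in SN2 fashion; both β-substituents are methyl, so no new alkene geometry arises and the conjugated tetrasubstituted enone forms directly with all 15 skeletal carbons.

Step 6
Reactants: 11 (E)-6-methyl-3-(propan-2-ylidene)undec-5-en-9-yn-2-one
Product: 13 tert-butyldimethyl{[(5E)-6-methyl-3-(propan-2-ylidene)undeca-1,5-dien-9-yn-2-yl]oxy}silane, via lithium dienolate 12 (not isolated)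
Conditions: LiN(iPr)2 (1.1 equiv), THF, −78 °C; TBSCl, DMPU, −78 to 0 °C; filtration through Et3N-washed silica
Reagents that add atoms: tert-butyldimethylsilyl chloride, CC(C)(C)[Si](C)(C)Cl
Why: Kinetic enolisation and O-silylation, in which the only α-hydrogens are those of the acetyl methyl (C9) and are removed faster than the γ-hydrogens of the twisted enone at −78 °C, which fixes the cross-conjugated 2-silyloxydiene whose CH2 terminus is the nucleophile of the cascade.

Step 7
Reactants: 13 tert-butyldimethyl{[(5E)-6-methyl-3-(propan-2-ylidene)undeca-1,5-dien-9-yn-2-yl]oxy}silane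
Product: 14 (5R,10R)-eudesma-3,7(11)-dien-8-one
Conditions: [DTBM-MeO-BIPHEP](AuCl)2 (3 mol %; ligand antipode chosen for 5R,10R), AgSbF6 (3 mol %), MeOH (2 equiv), toluene, −20 °C
Reagents that add atoms: none
Why: Proposed new method: the cationic monovalent gold centre binds the C3≡C4 alkyne, C5 of the E-alkene attacks C4 anti to gold in the 6-endo-dig mode that 1,5-enynes prefer (charge builds up at tertiary C10), and the CH2 terminus C9 of the silyl dienol ether traps C10 antiperiplanar in a chair/half-chair array, so the E geometry is translated into the trans 5α-H/10β-Me fusion (Stork–Eschenmoser), MeOH takes the silyl group and the proton so released cleaves the C3–Au bond, while the chiral bisphosphine pocket selects the alkene face and thereby sets C5 (R) and C10 (R); the closest known reaction types are the enantioselective alkyne-initiated polyene cyclisation with bisphosphine digold catalysts, the 6-endo-dig cyclisation of methyl-capped 1,5-enynes with tethered nucleophiles, and silyl-enol-ether-terminated cation–olefin cyclisations, and new here are their combination and the cross-conjugated dienol silane that delivers the 7(11)-en-8-one directly.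

Step 8
Reactants: 14 (5R,10R)-eudesma-3,7(11)-dien-8-one
Product: 17 (3S,4R,5R,10R)-4-acetoxy-3-hydroxyeudesm-7(11)-en-8-one, via iodo acetate 15 (not isolated), via acetoxonium ion 16 (not isolated)
Conditions: I2 (1.05 equiv), AgOAc (2.3 equiv), AcOH, rt, dark; then H2O/AcOH, 50 °C; filter
Reagents that add atoms: silver acetate AgOAc, CC(=O)[O-].[Ag+]; water, O
Why: Woodward–Prévost cis-hydroxylation, in which iodonium forms on the open α face (the β face is shielded by the axial C10 methyl), acetate opens it trans-diaxially at tertiary C4 to give 15, silver-assisted loss of the axial iodide with anchimeric help inverts C3 and gives the β-cis ion 16, and water adds at the cationic carbon with stereoelectronic collapse to axial ester/equatorial alcohol, which sets C3 (S) and C4 (R) and places the acetate on the hindered tertiary oxygen without a separate acetylation; the electron-poor tetrasubstituted enone C=C does not react.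

Step 9
Reactants: 17 (3S,4R,5R,10R)-4-acetoxy-3-hydroxyeudesm-7(11)-en-8-one; 18 angelic acid
Product: 20 (3S,4R,5R,10R)-4-acetoxy-3-[(Z)-2-methylbut-2-enoyloxy]eudesm-7(11)-en-8-one, via mixed anhydride 19 (not isolated)
Conditions: 18 (3 equiv), 2,4,6-trichlorobenzoyl chloride (3 equiv), Et3N (3 equiv), toluene, rt; then 17, 80 °C
Reagents that add atoms: none
Why: Yamaguchi-type mixed-anhydride esterification run without DMAP, the standard way to make angelates, in which the alcohol attacks the less hindered angeloyl carbonyl and neither a nucleophilic catalyst nor free amine is left to isomerise Z to E or to move the neighbouring acetate; the C3–O bond is not broken, so the configuration is retained.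

## Compound list

1 | geranyl acetate, (E)-3,7-dimethylocta-2,6-dien-1-yl acetate | CC(C)=CCC/C(C)=C/COC(C)=O | starting material
2 | (E)-5-(5,5-dimethyl-1,2,4-trioxolan-3-yl)-3-methylpent-2-en-1-yl acetate (secondary ozonide, racemic at the ring CH) | CC1(C)OOC(CC/C(C)=C/COC(C)=O)O1 | intermediate (not isolated)
3 | (E)-3-methyl-6-oxohex-2-en-1-yl acetate | O=CCC/C(C)=C/COC(C)=O | intermediate
4 | (E)-3-methylhept-2-en-6-yn-1-yl acetate | C#CCC/C(C)=C/COC(C)=O | intermediate (not isolated)
5 | (E)-3-methylhept-2-en-6-yn-1-ol | C#CCC/C(C)=C/CO | intermediate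
6 | dilithium alkoxide/acetylide of 5 | [Li+].[Li+].[C-]#CCC/C(C)=C/C[O-] | intermediate (not isolated)
7 | (E)-3-methyloct-2-en-6-yn-1-ol | CC#CCC/C(C)=C/CO | intermediate
8 | (E)-1-bromo-3-methyloct-2-en-6-yne | CC#CCC/C(C)=C/CBr | intermediate
9 | pent-3-yn-2-one | CC#CC(C)=O | starting material
10 | lithium 4-methylpenta-2,3-dien-2-olate | CC(C)=C=C(C)[O-].[Li+] | intermediate (not isolated)
11 | (E)-6-methyl-3-(propan-2-ylidene)undec-5-en-9-yn-2-one | CC#CCC/C(C)=C/CC(=C(C)C)C(C)=O | intermediate
12 | lithium (5E)-6-methyl-3-(propan-2-ylidene)undeca-1,5-dien-9-yn-2-olate | [Li+].[O-]C(=C)C(=C(C)C)C/C=C(C)/CCC#CC | intermediate (not isolated)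
13 | tert-butyldimethyl{[(5E)-6-methyl-3-(propan-2-ylidene)undeca-1,5-dien-9-yn-2-yl]oxy}silane | C=C(O[Si](C)(C)C(C)(C)C)C(=C(C)C)C/C=C(C)/CCC#CC | intermediate
14 | (5R,10R)-eudesma-3,7(11)-dien-8-one, i.e. (4aR,8aR)-5,8a-dimethyl-3-(propan-2-ylidene)-3,4,4a,7,8,8a-hexahydronaphthalen-2(1H)-one; 5α-H, 10β-Me | CC1=CCC[C@]2(C)CC(=O)C(=C(C)C)C[C@@H]12 | intermediate
15 | (3R,4R,5R,10R)-4-acetoxy-3-iodoeudesm-7(11)-en-8-one (3α-I axial, 4β-OAc axial) | I[C@@H]1CC[C@]2(C)CC(=O)C(=C(C)C)C[C@H]2[C@@]1(C)OC(C)=O | intermediate (not isolated)
16 | 3β,4β-cis-fused 2-methyl-1,3-dioxolan-2-ylium (acetoxonium) acetate of the eudesm-7(11)-en-8-one core | CC1=[O+][C@H]2CC[C@]3(C)CC(=O)C(=C(C)C)C[C@H]3[C@@]2(C)O1.CC(=O)[O-] | intermediate (not isolated)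
17 | (3S,4R,5R,10R)-4-acetoxy-3-hydroxyeudesm-7(11)-en-8-one (3β-OH equatorial, 4β-OAc axial) | O[C@H]1CC[C@]2(C)CC(=O)C(=C(C)C)C[C@H]2[C@@]1(C)OC(C)=O | intermediate
18 | angelic acid, (Z)-2-methylbut-2-enoic acid | C/C=C(/C)C(=O)O | starting material
19 | (Z)-2-methylbut-2-enoic 2,4,6-trichlorobenzoic anhydride | C/C=C(/C)C(=O)OC(=O)c1c(Cl)cc(Cl)cc1Cl | intermediate (not isolated)
20 | (3S,4R,5R,10R)-4-acetoxy-3-[(Z)-2-methylbut-2-enoyloxy]eudesm-7(11)-en-8-one (3β-angeloyloxy-4β-acetoxyeudesm-7(11)-en-8-one, CNP0141494.2) | C/C=C(/C)C(=O)O[C@H]1CC[C@]2(C)CC(=O)C(=C(C)C)C[C@H]2[C@@]1(C)OC(C)=O | target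

## Step count and risks

Total step count: 9. Longest linear sequence: 9 (1 to 20). Compounds 9 and 18 are bought.

### Steps most likely to fail

**Step 7, the enantioselective bicyclisation.**
- Risks: modest ee, because gold sits anti to the bond being formed. Other risks are diversion of the 1,5-enyne to a bicyclo[3.1.0]hexene or a 5-exo product, proton loss after ring A, and methanolysis of the enol silane back to 11.
- Fallback: give up catalyst control and resolve. Setting out from 13, Ph3PAuCl/AgSbF6 with MeOH in CH2Cl2 runs the same cascade without a chiral ligand. This stays close to known methylalkyne-initiated 6-endo cyclisations.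
- It gives the racemate, that is 14 mixed with its mirror image (5S,10S)-eudesma-3,7(11)-dien-8-one F1.
- Preparative chromatography on a chiral stationary phase (SFC) separates the two. The route is rejoined at 14, at the price of half the material.

**Step 8, the Woodward–Prévost reaction.**
- Risks: proton loss from the iodonium or tertiary cation stage to allylic products, ionisation of 16 at tertiary C4, and drift of the acetate to O3 on long heating.
- Fallback: build the same array by epoxide opening and inversion at C3.
- Setting out from 14, mCPBA epoxidises only the C3=C4 bond from the α face to give 3α,4α-epoxyeudesm-7(11)-en-8-one F2.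
- Warm AcOH opens it trans-diaxially at C4 to give 4β-acetoxy-3α-hydroxyeudesm-7(11)-en-8-one F3. In F3 the diaxial groups cannot exchange the acyl group.
- Dess–Martin periodinane then gives 4β-acetoxyeudesm-7(11)-ene-3,8-dione F4.
- NaBH4 in MeOH/CH2Cl2 at −78 °C, with an acidic quench, delivers hydride axially from the α face to the saturated C3 ketone. The hindered conjugated C8 ketone is left alone. This gives the equatorial 3β-alcohol, and the route is rejoined at 17.

**Step 5, the three-component coupling.**
- Risks: methyl–allyl coupling of residual cuprate with 8, sluggish C-alkylation of 10, and some SN2' attack.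
- Fallback: replace the ynone/cuprate pair by deconjugative alkylation of an enone.
- Setting out from 8, excess mesityl oxide is converted with KOtBu in THF/t-BuOH into its extended dienolate. This is alkylated at the α-carbon to give racemic (E)-6-methyl-3-(prop-1-en-2-yl)undec-5-en-9-yn-2-one F5.
- DBU in warm toluene moves the double bond into conjugation. Unconverted F5 is recycled, and the route is rejoined at 11 at the cost of one extra step.

## Further compounds

F1 | step 7 | (5S,10S)-eudesma-3,7(11)-dien-8-one | CC1=CCC[C@@]2(C)CC(=O)C(=C(C)C)C[C@H]12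
F2 | step 8 | 3α,4α-epoxyeudesm-7(11)-en-8-one | O1[C@@H]2CC[C@]3(C)CC(=O)C(=C(C)C)C[C@H]3[C@]12C
F3 | step 8 | 4β-acetoxy-3α-hydroxyeudesm-7(11)-en-8-one | O[C@@H]1CC[C@]2(C)CC(=O)C(=C(C)C)C[C@H]2[C@@]1(C)OC(C)=O
F4 | step 8 | 4β-acetoxyeudesm-7(11)-ene-3,8-dione | O=C1CC[C@]2(C)CC(=O)C(=C(C)C)C[C@H]2[C@@]1(C)OC(C)=O
F5 | step 5 | (E)-6-methyl-3-(prop-1-en-2-yl)undec-5-en-9-yn-2-one (racemic) | CC#CCC/C(C)=C/CC(C(C)=C)C(C)=O
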